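Suffix U marks the upper flavan (rings A, C, B), L the lower flavan-3,4-diol (rings D, F, E). The route rests on disconnecting O1-U–C2-U. C2-U is benzylic and para to the ring B hydroxyl, so it can become a p-quinone methide carbon; C4-U bears two identical 2-hydroxy-3,4-bis(benzyloxy)phenyl groups, the future rings A and D. In one operation a chiral phosphoric acid dehydrates a racemic carbinol to that methide and one of the two enantiotopic phenols adds through oxygen, closing ring C and setting C2-U and C4-U together, 2,4-trans. The precursor is a 1-(4-hydroxyphenyl)-3,3-diarylpropan-1-ol with three free phenols. Ring F is then built on ring D.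

Key step: step 10

Remark on the catalyst: the sense of induction cannot be predicted, so (R)-TRIP, (R)-3,3'-bis(2,4,6-triisopropylphenyl)-1,1'-binaphthyl-2,2'-diyl hydrogen phosphate, is written; its mirror image serves if the (2R,4R) flavan forms.
Remark on ring F: the upper unit is too remote to bias the face of the flavonol, so the hydrogenation of step 17 is planned to give both all-cis diastereomers, and the one with the (2R,3R,4R) lower unit is carried on.
Remark on descriptors: the geometry at C4-U does not change after step 10, but its CIP letter depends on the substituents of ring D; from the bromide onwards the upper unit is therefore named (2S)-2,4-trans.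
Remark on the precursor: its phenols are freed without acid once the carbinol exists (the acetal is removed at the lactone stage, the ring B oxygen travels as a fluoride-labile silyl ether), since any acid would start uncatalysed, racemic ring closure.

Step 1
Reactants: 1 daphnetin (7,8-dihydroxy-2H-chromen-2-one)
Product: 2 7,8-bis(benzyloxy)-2H-chromen-2-one
Conditions: BnBr, K2CO3, DMF, 60 °C
Reagents that add atoms: benzyl bromide, BrCc1ccccc1
Why: Williamson etherification of both catechol hydroxyls; the lactone is inert to carbonate in dry DMF.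

Step 2
Reactants: 3 2,3-dihydroxybenzaldehyde
Product: 4 2,3-bis(benzyloxy)benzaldehyde
Conditions: BnBr, K2CO3, DMF, 60 °C
Reagents that add atoms: benzyl bromide, BrCc1ccccc1
Why: Williamson etherification; with excess base and halide in DMF the hydrogen-bonded 2-OH is alkylated as well.

Step 3
Reactants: 4 2,3-bis(benzyloxy)benzaldehyde
Product: 6 2,3-bis(benzyloxy)phenol, via aryl formate 5 (not isolated)
Conditions: mCPBA, CH2Cl2, 0 °C → rt; then K2CO3 (cat.), MeOH, rt
Reagents that add atoms: 3-chloroperoxybenzoic acid (mCPBA), OOC(=O)c1cccc(Cl)c1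
Why: Baeyer–Villiger oxidation in which the electron-rich aryl group migrates in preference to hydride, followed by methanolysis of the formate (overall the Dakin-type change of CHO into OH).

Step 4
Reactants: 6 2,3-bis(benzyloxy)phenol
Product: 7 1,2-bis(benzyloxy)-3-(methoxymethoxy)benzene
Conditions: NaH, THF, 0 °C; MOMCl, 0 °C → rt
Reagents that add atoms: chloromethyl methyl ether, COCCl
Why: Williamson-type O-alkylation of the sodium phenoxide installs the acetal that will direct the ortho-lithiation.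

Step 5
Reactants: 7 1,2-bis(benzyloxy)-3-(methoxymethoxy)benzene; 2 7,8-bis(benzyloxy)-2H-chromen-2-one
Product: 11 rac-7,8-bis(benzyloxy)-4-[3,4-bis(benzyloxy)-2-(methoxymethoxy)phenyl]chroman-2-one, via aryllithium 8 (not isolated), via arylmagnesium bromide 9 (not isolated), via silyl ketene acetal 10 (not isolated)
Conditions: 7, n-BuLi, THF, 0 °C; MgBr2·OEt2, −20 °C; CuBr·SMe2 (20 mol%), Me3SiCl, 2, −40 → 0 °C; 1 M HCl, 0 °C
Reagents that add atoms: none
Why: Directed ortho-metalation next to the methoxymethoxy group (a stronger director than benzyloxy), transmetalation to magnesium, then copper-catalysed conjugate addition of the aryl Grignard reagent to the coumarin, with Me3SiCl trapping the enolate as 10 to favour 1,4- over 1,2-attack; the new centre is racemic, which is of no consequence because it stops being a stereocentre once the lactol is opened in step 8 and both aryl groups are alike.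

Step 6
Reactants: 11 rac-7,8-bis(benzyloxy)-4-[3,4-bis(benzyloxy)-2-(methoxymethoxy)phenyl]chroman-2-one
Product: 12 rac-7,8-bis(benzyloxy)-4-[3,4-bis(benzyloxy)-2-hydroxyphenyl]chroman-2-one
Conditions: 3 M HCl, THF, 45 °C
Reagents that add atoms: none
Why: Acid hydrolysis of the methoxymethyl acetal, placed here because no acid-labile benzylic carbinol is present yet and the freed phenol can only exchange the lactone degenerately.

Step 7
Reactants: 12 rac-7,8-bis(benzyloxy)-4-[3,4-bis(benzyloxy)-2-hydroxyphenyl]chroman-2-one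
Product: 13 7,8-bis(benzyloxy)-4-[3,4-bis(benzyloxy)-2-hydroxyphenyl]chroman-2-ol (racemic lactol; both C2 epimers)
Conditions: i-Bu2AlH (2.3 equiv), CH2Cl2, −78 °C; aq KNaC4H4O6 (tartrate) work-up
Reagents that add atoms: none
Why: Partial reduction of a lactone to the lactol (the aluminium hemiacetal is stable at −78 °C and one further equivalent is consumed by the phenol); the neutral work-up is chosen so that the lactol does not close onto the second phenol as a bridged acetal.

Step 8
Reactants: 13 7,8-bis(benzyloxy)-4-[3,4-bis(benzyloxy)-2-hydroxyphenyl]chroman-2-ol; 14 (4-bromophenoxy)(tert-butyl)dimethylsilane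
Product: 16 rac-1-[4-(tert-butyldimethylsilyloxy)phenyl]-3,3-bis[3,4-bis(benzyloxy)-2-hydroxyphenyl]propan-1-ol, via Grignard reagent 15 (not isolated)
Conditions: 14, Mg, THF, 50 °C; then 13 (4 equiv of 15 per 13), THF, 0 °C → rt; aq NH4Cl
Reagents that add atoms: none
Why: Grignard addition to the hydroxy aldehyde that the lactol releases on deprotonation; the carbinol forms racemic, which is immaterial because this centre becomes the methide carbon.

Step 9
Reactants: 16 rac-1-[4-(tert-butyldimethylsilyloxy)phenyl]-3,3-bis[3,4-bis(benzyloxy)-2-hydroxyphenyl]propan-1-ol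
Product: 17 rac-1-(4-hydroxyphenyl)-3,3-bis[3,4-bis(benzyloxy)-2-hydroxyphenyl]propan-1-ol
Conditions: Bu4NF, AcOH, THF, 0 °C
Reagents that add atoms: none
Why: Fluoride-induced cleavage of the aryl silyl ether under buffered conditions that leave the ionisable benzylic carbinol intact; the product is used at once and kept away from acidic supports.

Step 10
Reactants: 17 rac-1-(4-hydroxyphenyl)-3,3-bis[3,4-bis(benzyloxy)-2-hydroxyphenyl]propan-1-ol
Product: 19 4-{(2S,4S)-7,8-bis(benzyloxy)-4-[3,4-bis(benzyloxy)-2-hydroxyphenyl]chroman-2-yl}phenol (2,4-trans; the 4'-OH and the OH of the future ring D stay free), via p-quinone methide 18 (not isolated)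
Conditions: (R)-TRIP (10 mol%), 5 Å MS, toluene, 0 °C
Reagents that add atoms: none
Why: Proposed new method: the acid ionises the p-hydroxybenzylic carbinol of 17 to the ring B p-quinone methide 18 and remains hydrogen-bonded to its carbonyl oxygen and to one ortho-phenol, whose oxygen then adds to the methide carbon (oxa-1,6-addition), re-aromatising ring B and forming O1-U–C2-U. The closest known reaction type is the chiral phosphoric acid catalysed 1,6-addition of heteroatom and carbon nucleophiles to p-quinone methides formed in situ from p-hydroxybenzyl alcohols, together with the acid-mediated closure of 1-aryl-3-(2-hydroxyaryl)propan-1-ols to flavans; untested is the choice between two enantiotopic nucleophilic groups. Ring C closes 6-exo-trig, the exocyclic C2-U=C1' bond of the methide being the acceptor. C2-U is controlled by the face of the methide left open in the catalyst pocket and C4-U by which of the two enantiotopic aryl groups delivers O1-U; both choices are coupled in a half-chair transition state with ring B equatorial and the spectator aryl pseudoaxial, away from H5 of the reacting ring, which is the 2,4-trans arrangement. The step needs face selectivity, group selectivity, O- over C-attack and kinetic control at once; the ortho-hydroxyl placed for a six-membered closure (C-attack would need a five-membered indane closure), the two-point hydrogen bonding that only a phenolic OH can offer, and low temperature with sieves and a weakly acidic catalyst to suppress reopening of the benzylic ether secure them. Since no stereocentre of 17 survives, the racemic carbinol converges on one product.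

Step 11
Reactants: 19 4-{(2S,4S)-7,8-bis(benzyloxy)-4-[3,4-bis(benzyloxy)-2-hydroxyphenyl]chroman-2-yl}phenol
Product: 20 tert-butyl(4-{(2S,4S)-7,8-bis(benzyloxy)-4-[3,4-bis(benzyloxy)-2-hydroxyphenyl]chroman-2-yl}phenoxy)dimethylsilane
Conditions: TBSCl (1.1 equiv), imidazole, CH2Cl2, 0 °C
Reagents that add atoms: tert-butyldimethylsilyl chloride, CC(C)(C)[Si](C)(C)Cl
Why: Silylation of a phenol, selective for the unhindered 4'-OH because the other phenol is flanked by a benzyloxy group and the diarylmethine.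

Step 12
Reactants: 20 tert-butyl(4-{(2S,4S)-7,8-bis(benzyloxy)-4-[3,4-bis(benzyloxy)-2-hydroxyphenyl]chroman-2-yl}phenoxy)dimethylsilane
Product: 21 tert-butyl(4-{(2S)-2,4-trans-7,8-bis(benzyloxy)-4-[3,4-bis(benzyloxy)-5-bromo-2-hydroxyphenyl]chroman-2-yl}phenoxy)dimethylsilane
Conditions: NBS (1.0 equiv), MeCN/CH2Cl2, −40 °C, dark
Reagents that add atoms: N-bromosuccinimide, O=C1CCC(=O)N1Br
Why: Electrophilic aromatic bromination directed by the only free phenol to its para position (the future C4a-L), both ortho positions being blocked and all other rings carrying only ether donors.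

Step 13
Reactants: 21 tert-butyl(4-{(2S)-2,4-trans-7,8-bis(benzyloxy)-4-[3,4-bis(benzyloxy)-5-bromo-2-hydroxyphenyl]chroman-2-yl}phenoxy)dimethylsilane
Product: 22 (2S)-2,4-trans-7,8-bis(benzyloxy)-2-(4-benzyloxyphenyl)-4-[2,3,4-tris(benzyloxy)-5-bromophenyl]chroman
Conditions: BnBr, K2CO3, CsF, DMF, rt → 40 °C
Reagents that add atoms: benzyl bromide, BrCc1ccccc1
Why: Williamson etherification of the hindered phenol together with fluoride-induced desilylative benzylation of the silyl ether, so that both oxygens end as benzyl ethers in one operation (benzyl bromide is present before fluoride is added, so the ring B phenoxide is trapped at once).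

Step 14
Reactants: 22 (2S)-2,4-trans-7,8-bis(benzyloxy)-2-(4-benzyloxyphenyl)-4-[2,3,4-tris(benzyloxy)-5-bromophenyl]chroman
Product: 24 1-{2,3,4-tris(benzyloxy)-5-[(2S)-2,4-trans-7,8-bis(benzyloxy)-2-(4-benzyloxyphenyl)chroman-4-yl]phenyl}ethan-1-one, via aryllithium 23 (not isolated)
Conditions: n-BuLi, THF, −78 °C; then MeC(O)N(OMe)Me, −78 → 0 °C
Reagents that add atoms: N-methoxy-N-methylacetamide, CC(=O)N(C)OC
Why: Bromine–lithium exchange followed by acylation with an N-methoxy-N-methylamide, whose chelated tetrahedral adduct prevents a second addition.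

Step 15
Reactants: 24 1-{2,3,4-tris(benzyloxy)-5-[(2S)-2,4-trans-7,8-bis(benzyloxy)-2-(4-benzyloxyphenyl)chroman-4-yl]phenyl}ethan-1-one
Product: 25 1-{3,4-bis(benzyloxy)-2-hydroxy-5-[(2S)-2,4-trans-7,8-bis(benzyloxy)-2-(4-benzyloxyphenyl)chroman-4-yl]phenyl}ethan-1-one
Conditions: MgBr2·OEt2, toluene/Et2O, 50 °C
Reagents that add atoms: none
Why: Chelation-controlled ether cleavage: magnesium held between the ketone oxygen and the ortho ether oxygen activates only that benzyl group toward bromide, which releases O8a-L and leaves the five other benzyl ethers.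

Step 16
Reactants: 25 1-{3,4-bis(benzyloxy)-2-hydroxy-5-[(2S)-2,4-trans-7,8-bis(benzyloxy)-2-(4-benzyloxyphenyl)chroman-4-yl]phenyl}ethan-1-one; 26 4-benzyloxybenzaldehyde
Product: 28 7,8-bis(benzyloxy)-2-(4-benzyloxyphenyl)-3-hydroxy-6-[(2S)-2,4-trans-7,8-bis(benzyloxy)-2-(4-benzyloxyphenyl)chroman-4-yl]-4H-chromen-4-one, via chalcone 27 (not isolated)
Conditions: KOH (aq), EtOH/THF, rt; then H2O2 (30%), 0 °C → rt
Reagents that add atoms: hydrogen peroxide, OO
Why: Claisen–Schmidt condensation to the (E)-2'-hydroxychalcone and Algar–Flynn–Oyamada oxidative cyclisation in the same flask; the lack of a 6'-substituent favours the flavonol over the aurone.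

Step 17
Reactants: 28 7,8-bis(benzyloxy)-2-(4-benzyloxyphenyl)-3-hydroxy-6-[(2S)-2,4-trans-7,8-bis(benzyloxy)-2-(4-benzyloxyphenyl)chroman-4-yl]-4H-chromen-4-one
Product: 29 (2R,3R,4R)-7,8-bis(benzyloxy)-2-(4-benzyloxyphenyl)-6-[(2S)-2,4-trans-7,8-bis(benzyloxy)-2-(4-benzyloxyphenyl)chroman-4-yl]chromane-3,4-diol (2,3-cis-3,4-cis)
Conditions: H2 (5 bar), PtO2, THF/EtOH, rt; chromatographic separation of the two all-cis diastereomers
Reagents that add atoms: none
Why: Heterogeneous catalytic hydrogenation of a flavonol to the flavan-3,4-diol, in which all three hydrogens reach C2-L, C3-L and C4-L from the catalyst face and so fix the 2,3-cis-3,4-cis relation; both faces are expected to be used, the diastereomer with the mirror-image (2S,3S,4S) lower unit is removed, and platinum is chosen because it cleaves aryl benzyl ethers only slowly.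

Step 18
Reactants: 29 (2R,3R,4R)-7,8-bis(benzyloxy)-2-(4-benzyloxyphenyl)-6-[(2S)-2,4-trans-7,8-bis(benzyloxy)-2-(4-benzyloxyphenyl)chroman-4-yl]chromane-3,4-diol
Product: 30 (2R,3R,4R)-6-[(2S,4S)-7,8-dihydroxy-2-(4-hydroxyphenyl)chroman-4-yl]-2-(4-hydroxyphenyl)chromane-3,4,7,8-tetrol (CNP0209379.1)
Conditions: H2 (1 atm), Pd(OH)2/C, EtOAc/MeOH, rt
Reagents that add atoms: none
Why: Hydrogenolysis of the six aryl benzyl ethers under neutral, low-pressure conditions, which is expected to be much faster than cleavage of the benzylic C4-L–OH or of the ring ether bonds; no stereocentre is touched.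

Compound list
1 | daphnetin (7,8-dihydroxy-2H-chromen-2-one) | O=c1ccc2ccc(O)c(O)c2o1 | starting material
2 | 7,8-bis(benzyloxy)-2H-chromen-2-one | O=c1ccc2ccc(OCc3ccccc3)c(OCc3ccccc3)c2o1 | intermediate
3 | 2,3-dihydroxybenzaldehyde | O=Cc1cccc(O)c1O | starting material
4 | 2,3-bis(benzyloxy)benzaldehyde | O=Cc1cccc(OCc2ccccc2)c1OCc1ccccc1 | intermediate
5 | 2,3-bis(benzyloxy)phenyl formate | O=COc1cccc(OCc2ccccc2)c1OCc1ccccc1 | intermediate
6 | 2,3-bis(benzyloxy)phenol | Oc1cccc(OCc2ccccc2)c1OCc1ccccc1 | intermediate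
7 | 1,2-bis(benzyloxy)-3-(methoxymethoxy)benzene | COCOc1cccc(OCc2ccccc2)c1OCc1ccccc1 | intermediate
8 | [3,4-bis(benzyloxy)-2-(methoxymethoxy)phenyl]lithium | [Li]c1ccc(OCc2ccccc2)c(OCc2ccccc2)c1OCOC | intermediate
9 | [3,4-bis(benzyloxy)-2-(methoxymethoxy)phenyl]magnesium bromide | Br[Mg]c1ccc(OCc2ccccc2)c(OCc2ccccc2)c1OCOC | intermediate
10 | rac-7,8-bis(benzyloxy)-4-[3,4-bis(benzyloxy)-2-(methoxymethoxy)phenyl]-2-(trimethylsilyloxy)-4H-chromene | C[Si](C)(C)OC1=CC(c2ccc(OCc3ccccc3)c(OCc3ccccc3)c2OCOC)c2ccc(OCc3ccccc3)c(OCc3ccccc3)c2O1 | intermediate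
11 | rac-7,8-bis(benzyloxy)-4-[3,4-bis(benzyloxy)-2-(methoxymethoxy)phenyl]chroman-2-one | O=C1CC(c2ccc(OCc3ccccc3)c(OCc3ccccc3)c2OCOC)c2ccc(OCc3ccccc3)c(OCc3ccccc3)c2O1 | intermediate
12 | rac-7,8-bis(benzyloxy)-4-[3,4-bis(benzyloxy)-2-hydroxyphenyl]chroman-2-one | O=C1CC(c2ccc(OCc3ccccc3)c(OCc3ccccc3)c2O)c2ccc(OCc3ccccc3)c(OCc3ccccc3)c2O1 | intermediate
13 | 7,8-bis(benzyloxy)-4-[3,4-bis(benzyloxy)-2-hydroxyphenyl]chroman-2-ol (racemic lactol; both C2 epimers) | OC1CC(c2ccc(OCc3ccccc3)c(OCc3ccccc3)c2O)c2ccc(OCc3ccccc3)c(OCc3ccccc3)c2O1 | intermediate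
14 | (4-bromophenoxy)(tert-butyl)dimethylsilane | CC(C)(C)[Si](C)(C)Oc1ccc(Br)cc1 | starting material
15 | [4-(tert-butyldimethylsilyloxy)phenyl]magnesium bromide | CC(C)(C)[Si](C)(C)Oc1ccc([Mg]Br)cc1 | intermediate
16 | rac-1-[4-(tert-butyldimethylsilyloxy)phenyl]-3,3-bis[3,4-bis(benzyloxy)-2-hydroxyphenyl]propan-1-ol | CC(C)(C)[Si](C)(C)Oc1ccc(C(O)CC(c2ccc(OCc3ccccc3)c(OCc3ccccc3)c2O)c2ccc(OCc3ccccc3)c(OCc3ccccc3)c2O)cc1 | intermediate
17 | rac-1-(4-hydroxyphenyl)-3,3-bis[3,4-bis(benzyloxy)-2-hydroxyphenyl]propan-1-ol | OC(CC(c1ccc(OCc2ccccc2)c(OCc2ccccc2)c1O)c1ccc(OCc2ccccc2)c(OCc2ccccc2)c1O)c1ccc(O)cc1 | intermediate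
18 | 4-{3,3-bis[3,4-bis(benzyloxy)-2-hydroxyphenyl]propylidene}cyclohexa-2,5-dien-1-one (ring B p-quinone methide) | O=C1C=CC(=CCC(c2ccc(OCc3ccccc3)c(OCc3ccccc3)c2O)c2ccc(OCc3ccccc3)c(OCc3ccccc3)c2O)C=C1 | intermediate
19 | 4-{(2S,4S)-7,8-bis(benzyloxy)-4-[3,4-bis(benzyloxy)-2-hydroxyphenyl]chroman-2-yl}phenol (2,4-trans) | Oc1ccc([C@@H]2C[C@@H](c3ccc(OCc4ccccc4)c(OCc4ccccc4)c3O)c3ccc(OCc4ccccc4)c(OCc4ccccc4)c3O2)cc1 | intermediate
20 | tert-butyl(4-{(2S,4S)-7,8-bis(benzyloxy)-4-[3,4-bis(benzyloxy)-2-hydroxyphenyl]chroman-2-yl}phenoxy)dimethylsilane | CC(C)(C)[Si](C)(C)Oc1ccc([C@@H]2C[C@@H](c3ccc(OCc4ccccc4)c(OCc4ccccc4)c3O)c3ccc(OCc4ccccc4)c(OCc4ccccc4)c3O2)cc1 | intermediate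
21 | tert-butyl(4-{(2S)-2,4-trans-7,8-bis(benzyloxy)-4-[3,4-bis(benzyloxy)-5-bromo-2-hydroxyphenyl]chroman-2-yl}phenoxy)dimethylsilane | CC(C)(C)[Si](C)(C)Oc1ccc([C@@H]2C[C@@H](c3cc(Br)c(OCc4ccccc4)c(OCc4ccccc4)c3O)c3ccc(OCc4ccccc4)c(OCc4ccccc4)c3O2)cc1 | intermediate
22 | (2S)-2,4-trans-7,8-bis(benzyloxy)-2-(4-benzyloxyphenyl)-4-[2,3,4-tris(benzyloxy)-5-bromophenyl]chroman | c1ccccc1COc1ccc([C@@H]2C[C@@H](c3cc(Br)c(OCc4ccccc4)c(OCc4ccccc4)c3OCc3ccccc3)c3ccc(OCc4ccccc4)c(OCc4ccccc4)c3O2)cc1 | intermediate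
23 | {2,3,4-tris(benzyloxy)-5-[(2S)-2,4-trans-7,8-bis(benzyloxy)-2-(4-benzyloxyphenyl)chroman-4-yl]phenyl}lithium | c1ccccc1COc1ccc([C@@H]2C[C@@H](c3cc([Li])c(OCc4ccccc4)c(OCc4ccccc4)c3OCc3ccccc3)c3ccc(OCc4ccccc4)c(OCc4ccccc4)c3O2)cc1 | intermediate
24 | 1-{2,3,4-tris(benzyloxy)-5-[(2S)-2,4-trans-7,8-bis(benzyloxy)-2-(4-benzyloxyphenyl)chroman-4-yl]phenyl}ethan-1-one | c1ccccc1COc1ccc([C@@H]2C[C@@H](c3cc(C(C)=O)c(OCc4ccccc4)c(OCc4ccccc4)c3OCc3ccccc3)c3ccc(OCc4ccccc4)c(OCc4ccccc4)c3O2)cc1 | intermediate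
25 | 1-{3,4-bis(benzyloxy)-2-hydroxy-5-[(2S)-2,4-trans-7,8-bis(benzyloxy)-2-(4-benzyloxyphenyl)chroman-4-yl]phenyl}ethan-1-one | c1ccccc1COc1ccc([C@@H]2C[C@@H](c3cc(C(C)=O)c(O)c(OCc4ccccc4)c3OCc3ccccc3)c3ccc(OCc4ccccc4)c(OCc4ccccc4)c3O2)cc1 | intermediate
26 | 4-benzyloxybenzaldehyde | O=Cc1ccc(OCc2ccccc2)cc1 | starting material
27 | (E)-1-{3,4-bis(benzyloxy)-2-hydroxy-5-[(2S)-2,4-trans-7,8-bis(benzyloxy)-2-(4-benzyloxyphenyl)chroman-4-yl]phenyl}-3-(4-benzyloxyphenyl)prop-2-en-1-one | c1ccccc1COc1ccc([C@@H]2C[C@@H](c3cc(C(=O)/C=C/c5ccc(OCc6ccccc6)cc5)c(O)c(OCc4ccccc4)c3OCc3ccccc3)c3ccc(OCc4ccccc4)c(OCc4ccccc4)c3O2)cc1 | intermediate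
28 | 7,8-bis(benzyloxy)-2-(4-benzyloxyphenyl)-3-hydroxy-6-[(2S)-2,4-trans-7,8-bis(benzyloxy)-2-(4-benzyloxyphenyl)chroman-4-yl]-4H-chromen-4-one | c1ccccc1COc1ccc([C@@H]2C[C@@H](c3cc4c(c(OCc5ccccc5)c3OCc3ccccc3)oc(-c3ccc(OCc5ccccc5)cc3)c(O)c4=O)c3ccc(OCc5ccccc5)c(OCc5ccccc5)c3O2)cc1 | intermediate
29 | (2R,3R,4R)-7,8-bis(benzyloxy)-2-(4-benzyloxyphenyl)-6-[(2S)-2,4-trans-7,8-bis(benzyloxy)-2-(4-benzyloxyphenyl)chroman-4-yl]chromane-3,4-diol (2,3-cis-3,4-cis) | c1ccccc1COc1ccc([C@@H]2C[C@@H](c3cc4c(c(OCc5ccccc5)c3OCc3ccccc3)O[C@H](c3ccc(OCc5ccccc5)cc3)[C@H](O)[C@@H]4O)c3ccc(OCc5ccccc5)c(OCc5ccccc5)c3O2)cc1 | intermediate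
30 | (2R,3R,4R)-6-[(2S,4S)-7,8-dihydroxy-2-(4-hydroxyphenyl)chroman-4-yl]-2-(4-hydroxyphenyl)chromane-3,4,7,8-tetrol (CNP0209379.1) | Oc1ccc([C@@H]2C[C@@H](c3cc4c(c(O)c3O)O[C@H](c3ccc(O)cc3)[C@H](O)[C@@H]4O)c3ccc(O)c(O)c3O2)cc1 | target

Total step count: 18 steps.
Longest linear sequence: 17 steps (from 3 to 30, steps 2 to 18).

Steps most likely to fail

1. Step 10 (proposed new method). The uncatalysed or reversible ring closure may outrun the catalyst-bound pathway, so that the choice of methide face and of aryl group is lost, and C-alkylation by the electron-rich rings may compete. The fallback uses known chemistry, sets out from 16 and comes back at 20. Oxidation of the benzylic alcohol of 16 (MnO2, CH2Cl2, rt) should give the ketone 1-[4-(tert-butyldimethylsilyloxy)phenyl]-3,3-bis[3,4-bis(benzyloxy)-2-hydroxyphenyl]propan-1-one F1. Asymmetric transfer hydrogenation of this aryl ketone (RuCl(p-cymene)[(R,R)-TsDPEN], HCO2H/Et3N, rt) should give (R)-1-[4-(tert-butyldimethylsilyloxy)phenyl]-3,3-bis[3,4-bis(benzyloxy)-2-hydroxyphenyl]propan-1-ol F2. Mitsunobu etherification (PPh3, DIAD, THF, 0 °C) then closes ring C by SN2 displacement with inversion, so that C2-U is (S) whichever phenol attacks. The two phenols lead to the 2,4-trans and the 2,4-cis flavan; chromatography should give the 2,4-trans isomer, which is 20. Here C2-U is set by the reagent and C4-U by separation.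

2. Step 17. Hydrogenolysis of benzyl ethers and of the benzylic C4-L–O bond may compete with the slow saturation of the tetrasubstituted enol double bond, and the two all-cis diastereomers may resolve poorly at the ether stage. The fallback reverses the order of reduction and deprotection, sets out from 28 and comes back at 30. Hydrogenolysis first (H2, 1 atm, Pd(OH)2/C, THF/MeOH, rt), which leaves a flavonol untouched, should give 3,7,8-trihydroxy-2-(4-hydroxyphenyl)-6-[(2S,4S)-7,8-dihydroxy-2-(4-hydroxyphenyl)chroman-4-yl]-4H-chromen-4-one F3. Hydrogenation of this free flavonol over a catalyst with little tendency to cleave benzylic alcohols (H2, 60 bar, Raney Ni, EtOH, 50 °C) should give both all-cis diols, and preparative reversed-phase chromatography isolates 30.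

3. Step 5. Attack at the lactone carbonyl (1,2-addition) and a sluggish conjugate addition of a hindered ortho-alkoxyaryl nucleophile to an electron-rich coumarin may prevail. The fallback builds the diarylmethine symmetrically without the coumarin, sets out from 7 (through 8) and comes back at 12. Two equivalents of 8 with ethyl formate (THF, −78 °C → rt) should give bis[3,4-bis(benzyloxy)-2-(methoxymethoxy)phenyl]methanol F4. Mukaiyama-type SN1 substitution of this electron-rich benzhydrol with 1-(tert-butyldimethylsilyloxy)-1-methoxyethene (Bi(OTf)3 cat., CH2Cl2, −40 °C) should give methyl 3,3-bis[3,4-bis(benzyloxy)-2-(methoxymethoxy)phenyl]propanoate F5. Aqueous HCl in THF, then TsOH in warm toluene, removes both acetals and lactonises one phenol onto the ester to give 12.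

Further compounds
F1 | step 10 | 1-[4-(tert-butyldimethylsilyloxy)phenyl]-3,3-bis[3,4-bis(benzyloxy)-2-hydroxyphenyl]propan-1-one | CC(C)(C)[Si](C)(C)Oc1ccc(C(=O)CC(c2ccc(OCc3ccccc3)c(OCc3ccccc3)c2O)c2ccc(OCc3ccccc3)c(OCc3ccccc3)c2O)cc1
F2 | step 10 | (R)-1-[4-(tert-butyldimethylsilyloxy)phenyl]-3,3-bis[3,4-bis(benzyloxy)-2-hydroxyphenyl]propan-1-ol | CC(C)(C)[Si](C)(C)Oc1ccc([C@H](O)CC(c2ccc(OCc3ccccc3)c(OCc3ccccc3)c2O)c2ccc(OCc3ccccc3)c(OCc3ccccc3)c2O)cc1
F3 | step 17 | 3,7,8-trihydroxy-2-(4-hydroxyphenyl)-6-[(2S,4S)-7,8-dihydroxy-2-(4-hydroxyphenyl)chroman-4-yl]-4H-chromen-4-one | Oc1ccc([C@@H]2C[C@@H](c3cc4c(c(O)c3O)oc(-c3ccc(O)cc3)c(O)c4=O)c3ccc(O)c(O)c3O2)cc1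
F4 | step 5 | bis[3,4-bis(benzyloxy)-2-(methoxymethoxy)phenyl]methanol | OC(c1ccc(OCc2ccccc2)c(OCc2ccccc2)c1OCOC)c1ccc(OCc2ccccc2)c(OCc2ccccc2)c1OCOC
F5 | step 5 | methyl 3,3-bis[3,4-bis(benzyloxy)-2-(methoxymethoxy)phenyl]propanoate | COC(=O)CC(c1ccc(OCc2ccccc2)c(OCc2ccccc2)c1OCOC)c1ccc(OCc2ccccc2)c(OCc2ccccc2)c1OCOC
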